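A direct plan would start from the tartrate-derived (2S,3S)-oxirane-2,3-dicarbaldehyde A1 and allylate both formyl groups to (4S,5R,6R,7S)-5,6-epoxydeca-1,9-diene-4,7-diol A2. It would then lengthen one vinyl group of the bis-silyl ether of A2 by hydroboration and alkyl–alkyl coupling, and lactonise the seco-acid (2Z)-6,7-epoxy-21-hydroxy-5,8-bis(triethylsilyloxy)docos-2-enoic acid A3. Its weakest steps would be three. First, the twofold allylation of A1: the labile dialdehyde would have to be attacked twice against its own erythro preference to reach the threo,threo array at C5 and C8. Second, the differentiation of the two homotopic vinyl groups of A2, which could only be statistical and would cost material and a recycling loop. Third, the macrolactonisation of A3, where the activated (Z)-enoyl group could isomerise or oligomerise, and which several protecting-group changes at C21 would have to precede.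

The route rests on the C6–C7 bond. The C5–C8 segment (carbinol, oxirane, carbinol) is locally C2-symmetric; with the oxirane replaced by a triple bond it becomes a but-2-yne-1,4-diol whose two halves are propargylic alcohols of the same sense, each made by transfer hydrogenation with one catalyst. Ring-closing alkyne metathesis of the diyne ester 16 then closes the 22-membered ring at C6≡C7 in one operation, the ester link having been made earlier by an intermolecular (Z)-olefination. The oxirane is made last, by trans-reduction and an epoxidation in which reagent and hydroxyl direction agree. Epoxy aldehyde, statistical desymmetrisation and macrolactonisation have no counterpart.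

Key step: step 11

Assumption: bis(2,2,2-trifluoroethyl)phosphonoacetic acid is taken as a catalogue reagent; positions are given in the numbering of the target (C1 lactone carbonyl, C21 lactone carbinol, C22 methyl).

Step 1
Reactants: 1 12-bromododecanoic acid; 2 1-(trimethylsilyl)propyne
Product: 4 15-bromopentadec-2-yn-4-one, via 12-bromododecanoyl chloride 3 (not isolated)
Conditions: (COCl)2, DMF (cat.), CH2Cl2, 0 °C → rt, evaporate; then 2 (1.2 equiv), AlCl3 (1.2 equiv), CH2Cl2, −20 → 0 °C; ice/1 M HCl
Reagents that add atoms: oxalyl chloride, O=C(Cl)C(Cl)=O (its chlorine is in intermediate 3 only)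
Why: Acid chloride formation followed by Friedel–Crafts-type ipso-acylation of the alkynylsilane (β-silyl vinyl cation, loss of Me3SiCl) should give the ynone with C7–C8 formed; no stereocentre is involved.

Step 2
Reactants: 4 15-bromopentadec-2-yn-4-one
Product: 5 (S)-15-bromopentadec-2-yn-4-ol
Conditions: RuCl[(S,S)-TsNCH(Ph)CH(Ph)NH2](η6-p-cymene) (1 mol%), i-PrOH, rt
Reagents that add atoms: none
Why: Noyori–Ikariya asymmetric transfer hydrogenation, in which hydride and proton pass from the Ru–H/N–H unit through a six-membered transition state with the alkynyl group under the η6-arene (as the aryl group of an aryl ketone), so that the (S,S)-catalyst should give the (S)-carbinol (C8) and leave the alkyl bromide alone.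

Step 3
Reactants: 5 (S)-15-bromopentadec-2-yn-4-ol
Product: 6 (S)-[(15-bromopentadec-2-yn-4-yl)oxy]triethylsilane
Conditions: Et3SiCl, imidazole, CH2Cl2, 0 °C → rt
Reagents that add atoms: chlorotriethylsilane, CC[Si](Cl)(CC)CC
Why: Imidazole-promoted silylation masks the propargylic hydroxyl for the Grignard step and for the metathesis catalyst without touching the stereocentre.

Step 4
Reactants: 6 (S)-[(15-bromopentadec-2-yn-4-yl)oxy]triethylsilane; 7 (R)-propylene oxide
Product: 9 (2R,15S)-15-(triethylsilyloxy)octadec-16-yn-2-ol, via Grignard reagent 8 (not isolated)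
Conditions: Mg, THF, 40 °C; then CuI (10 mol%), 7, THF, −30 → 0 °C; aq. NH4Cl
Reagents that add atoms: magnesium, [Mg] (in intermediate 8 only)
Why: Copper-catalysed SN2 opening of the terminal epoxide by the Grignard reagent at the unsubstituted carbon forms C19–C20 and carries the configuration of (R)-propylene oxide over to C21 unchanged.

Step 5
Reactants: 9 (2R,15S)-15-(triethylsilyloxy)octadec-16-yn-2-ol
Product: 10 (2R,15S)-15-(triethylsilyloxy)octadec-16-yn-2-yl [bis(2,2,2-trifluoroethoxy)phosphoryl]acetate
Conditions: (CF3CH2O)2P(O)CH2CO2H, N,N'-dicyclohexylcarbodiimide, 4-(dimethylamino)pyridine (cat.), CH2Cl2, 0 °C → rt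
Reagents that add atoms: bis(2,2,2-trifluoroethyl)phosphonoacetic acid, OC(=O)CP(=O)(OCC(F)(F)F)OCC(F)(F)F
Why: Steglich (carbodiimide) esterification acylates the only free hydroxyl at oxygen, so C21 keeps its configuration and the ester link of the future lactone is made intermolecularly.

Step 6
Reactants: 11 methyl malonyl chloride (methyl 3-chloro-3-oxopropanoate); 2 1-(trimethylsilyl)propyne
Product: 12 methyl 3-oxohex-4-ynoate
Conditions: AlCl3 (2.2 equiv), CH2Cl2, −20 → 0 °C; ice/1 M HCl
Reagents that add atoms: none
Why: The same Friedel–Crafts-type ipso-acylation of the alkynylsilane as in step 1, the β-keto ester being held as its aluminium chelate until work-up, should give the ynone with C5–C6 formed.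

Step 7
Reactants: 12 methyl 3-oxohex-4-ynoate
Product: 13 methyl (S)-3-hydroxyhex-4-ynoate
Conditions: RuCl[(S,S)-TsNCH(Ph)CH(Ph)NH2](η6-p-cymene) (2 mol%), HCO2H/Et3N (5:2), CH2Cl2, rt
Reagents that add atoms: none
Why: Asymmetric transfer hydrogenation as in step 2 with the same (S,S)-catalyst, the ynone carbonyl being far more reactive than the ester and formic acid making the reduction irreversible, should give the (S)-carbinol (C5).

Step 8
Reactants: 13 methyl (S)-3-hydroxyhex-4-ynoate
Product: 14 methyl (S)-3-(triethylsilyloxy)hex-4-ynoate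
Conditions: Et3SiCl, imidazole, CH2Cl2, 0 °C → rt
Reagents that add atoms: chlorotriethylsilane, CC[Si](Cl)(CC)CC
Why: Imidazole-promoted silylation protects the β-hydroxyl against retro-aldol cleavage and elimination in the next two steps; the stereocentre is not involved.

Step 9
Reactants: 14 methyl (S)-3-(triethylsilyloxy)hex-4-ynoate
Product: 15 (S)-3-(triethylsilyloxy)hex-4-ynal
Conditions: i-Bu2AlH (1.1 equiv), CH2Cl2, −78 °C; MeOH, then aq. Rochelle salt; used at once
Reagents that add atoms: none
Why: Partial ester reduction with i-Bu2AlH at −78 °C stops at the aluminium hemiacetal, which the β-silyloxy group stabilises, and releases the aldehyde on work-up without touching C5.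

Step 10
Reactants: 10 (2R,15S)-15-(triethylsilyloxy)octadec-16-yn-2-yl [bis(2,2,2-trifluoroethoxy)phosphoryl]acetate; 15 (S)-3-(triethylsilyloxy)hex-4-ynal
Product: 16 (2R,15S)-15-(triethylsilyloxy)octadec-16-yn-2-yl (2Z,5S)-5-(triethylsilyloxy)oct-2-en-6-ynoate
Conditions: 10, KN(SiMe3)2, 18-crown-6, THF, −78 °C; then 15, −78 °C
Reagents that add atoms: none
Why: Still–Gennari variant of the Horner–Wadsworth–Emmons olefination, in which the electron-poor phosphonate under dissociating conditions eliminates fast from the kinetic adduct, should join the fragments at C2=C3 as the (Z)-enoate at a temperature at which the β-silyloxy aldehyde does not eliminate.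

Step 11
Reactants: 16 (2R,15S)-15-(triethylsilyloxy)octadec-16-yn-2-yl (2Z,5S)-5-(triethylsilyloxy)oct-2-en-6-ynoate
Product: 17 (2Z,5S,8S,21R)-5,8-bis(triethylsilyloxy)docos-2-en-6-yn-21-olide
Conditions: [Mo(≡CC6H4-4-OMe)(OSiPh3)3] (10 mol%), 5 Å molecular sieves, toluene (2 mM), 60 → 80 °C
Reagents that add atoms: none
Why: Ring-closing alkyne metathesis: the molybdenum alkylidyne takes up one propynyl terminus by [2+2] cycloaddition and cycloreversion through a metallacyclobutadiene, the substrate-bound alkylidyne then meets the second propynyl group intramolecularly, and but-2-yne is expelled and trapped by the sieves, which drives the equilibrium. The closest known reaction type is the macrocyclisation of diyne esters carrying propargylic ethers with molybdenum alkylidynes bearing triarylsilanolate ligands. The 22-membered ring is closed end to end at C6≡C7, the bond that will later carry the oxirane, and no smaller ring can compete because a small cycloalkyne is too strained. No stereocentre is created: C5, C8 and C21 come in unchanged from steps 7, 2 and 4 because no bond to them is touched, and the triple bond is a geometry-free placeholder whose E-reduction in step 12 fixes the trans-oxirane. The selectivity needed is triple bond over (Z)-enoate and ring over oligomer; alkylidynes do not engage olefins or esters, and high dilution with reversible metathesis should return oligomers to the monomeric ring. Both alkynes are branched at the propargylic carbon, which slows initiation and is the reason for the higher loading and temperature.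

Step 12
Reactants: 17 (2Z,5S,8S,21R)-5,8-bis(triethylsilyloxy)docos-2-en-6-yn-21-olide
Product: 19 (2Z,5S,6E,8S,21R)-5,8-bis(triethylsilyloxy)docosa-2,6-dien-21-olide, via C6-triethoxysilyl cycloalkene 18 (not isolated)
Conditions: (EtO)3SiH, [(η5-C5Me5)Ru(MeCN)3]PF6 (10 mol%), CH2Cl2, 0 °C → rt; filter through silica; then AgF, THF/MeOH/H2O, rt, dark
Reagents that add atoms: triethoxysilane, CCO[SiH](OCC)OCC (its silyl group is in intermediate 18 only)
Why: Ruthenium-catalysed trans-hydrosilylation (formal anti addition of H–Si) followed by silver-fluoride-mediated protodesilylation with retention should turn the cycloalkyne into the (E)-cycloalkene, the site of silyl delivery being irrelevant and the (Z)-enoate being left alone.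

Step 13
Reactants: 19 (2Z,5S,6E,8S,21R)-5,8-bis(triethylsilyloxy)docosa-2,6-dien-21-olide
Product: 20 (2Z,5S,6E,8S,21R)-5,8-dihydroxydocosa-2,6-dien-21-olide
Conditions: HF·pyridine, pyridine, THF, 0 °C
Reagents that add atoms: none
Why: Pyridine-buffered fluoride cleavage of both triethylsilyl ethers should be too mild to ionise the allylic carbinols or to move the acyl group onto the C5 hydroxyl.

Step 14
Reactants: 20 (2Z,5S,6E,8S,21R)-5,8-dihydroxydocosa-2,6-dien-21-olide
Product: 21 CIML C, (2Z,5S,6R,7R,8S,21R)-6,7-epoxy-5,8-dihydroxydocos-2-en-21-olide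
Conditions: 1,2:4,5-di-O-isopropylidene-β-D-erythro-2,3-hexodiulo-2,6-pyranose (D-fructose-derived Shi ketone, 3 equiv), Oxone (2KHSO5·KHSO4·K2SO4), NaHCO3, MeCN/aq. Na2EDTA, pH 7–8, 0 °C
Reagents that add atoms: potassium peroxymonosulfate (active component of Oxone), [K+].[O-]S(=O)(=O)OO
Why: Shi epoxidation, in which the dioxirane formed from the ketone should transfer oxygen through a spiro transition state to the face of the (E)-alkene that gives the (6R,7R)-oxirane, the same face that hydrogen bonding from the two allylic hydroxyls favours (threo to both), while the electron-poor (Z)-enoate stays inert and the near-neutral protocol keeps the lactone from migrating to the C5 hydroxyl.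

**Compound list**
1 | 12-bromododecanoic acid | OC(=O)CCCCCCCCCCCBr | starting material
2 | 1-(trimethylsilyl)propyne | CC#C[Si](C)(C)C | starting material
3 | 12-bromododecanoyl chloride | ClC(=O)CCCCCCCCCCCBr | intermediate (not isolated)
4 | 15-bromopentadec-2-yn-4-one | CC#CC(=O)CCCCCCCCCCCBr | intermediate
5 | (S)-15-bromopentadec-2-yn-4-ol | CC#C[C@@H](O)CCCCCCCCCCCBr | intermediate
6 | (S)-[(15-bromopentadec-2-yn-4-yl)oxy]triethylsilane | CC#C[C@@H](O[Si](CC)(CC)CC)CCCCCCCCCCCBr | intermediate
7 | (R)-propylene oxide | C[C@@H]1CO1 | starting material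
8 | [(12S)-12-(triethylsilyloxy)pentadec-13-yn-1-yl]magnesium bromide | CC#C[C@@H](O[Si](CC)(CC)CC)CCCCCCCCCCC[Mg]Br | intermediate (not isolated)
9 | (2R,15S)-15-(triethylsilyloxy)octadec-16-yn-2-ol | C[C@@H](O)CCCCCCCCCCCC[C@H](O[Si](CC)(CC)CC)C#CC | intermediate
10 | (2R,15S)-15-(triethylsilyloxy)octadec-16-yn-2-yl [bis(2,2,2-trifluoroethoxy)phosphoryl]acetate | C[C@@H](OC(=O)CP(=O)(OCC(F)(F)F)OCC(F)(F)F)CCCCCCCCCCCC[C@H](O[Si](CC)(CC)CC)C#CC | intermediate
11 | methyl malonyl chloride (methyl 3-chloro-3-oxopropanoate) | COC(=O)CC(Cl)=O | starting material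
12 | methyl 3-oxohex-4-ynoate | CC#CC(=O)CC(=O)OC | intermediate
13 | methyl (S)-3-hydroxyhex-4-ynoate | CC#C[C@@H](O)CC(=O)OC | intermediate
14 | methyl (S)-3-(triethylsilyloxy)hex-4-ynoate | CC#C[C@@H](O[Si](CC)(CC)CC)CC(=O)OC | intermediate
15 | (S)-3-(triethylsilyloxy)hex-4-ynal | CC#C[C@@H](O[Si](CC)(CC)CC)CC=O | intermediate
16 | (2R,15S)-15-(triethylsilyloxy)octadec-16-yn-2-yl (2Z,5S)-5-(triethylsilyloxy)oct-2-en-6-ynoate | C[C@@H](OC(=O)/C=C\C[C@H](O[Si](CC)(CC)CC)C#CC)CCCCCCCCCCCC[C@H](O[Si](CC)(CC)CC)C#CC | intermediate
17 | (2Z,5S,8S,21R)-5,8-bis(triethylsilyloxy)docos-2-en-6-yn-21-olide, i.e. (3Z,6S,9S,22R)-22-methyl-6,9-bis(triethylsilyloxy)oxacyclodocos-3-en-7-yn-2-one | C[C@@H]1CCCCCCCCCCCC[C@H](O[Si](CC)(CC)CC)C#C[C@@H](O[Si](CC)(CC)CC)C/C=C\C(=O)O1 | intermediate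
18 | (2Z,5S,6Z,8S,21R)-6-(triethoxysilyl)-5,8-bis(triethylsilyloxy)docosa-2,6-dien-21-olide (C6-silyl isomer drawn; the C7-silyl isomer gives the same alkene) | C[C@@H]1CCCCCCCCCCCC[C@H](O[Si](CC)(CC)CC)/C=C(\[Si](OCC)(OCC)OCC)[C@@H](O[Si](CC)(CC)CC)C/C=C\C(=O)O1 | intermediate (not isolated)
19 | (2Z,5S,6E,8S,21R)-5,8-bis(triethylsilyloxy)docosa-2,6-dien-21-olide | C[C@@H]1CCCCCCCCCCCC[C@H](O[Si](CC)(CC)CC)/C=C/[C@@H](O[Si](CC)(CC)CC)C/C=C\C(=O)O1 | intermediate
20 | (2Z,5S,6E,8S,21R)-5,8-dihydroxydocosa-2,6-dien-21-olide | C[C@@H]1CCCCCCCCCCCC[C@H](O)/C=C/[C@@H](O)C/C=C\C(=O)O1 | intermediate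
21 | CIML C, (2Z,5S,6R,7R,8S,21R)-6,7-epoxy-5,8-dihydroxydocos-2-en-21-olide | C[C@@H]1CCCCCCCCCCCC[C@H](O)[C@H]2O[C@@H]2[C@@H](O)C/C=C\C(=O)O1 | target

Total step count: 14. Longest linear sequence: 10 steps (steps 1–5 and 10–14).

Steps most likely to fail:

Step 11. The two propargylic-branched alkynes may initiate slowly, so that oligomerisation or catalyst decay outruns ring closure. The fallback sets out from 16 and takes the triple bonds out of the ring-closing event. Semi-hydrogenation of both alkynes (H2, Pd/CaCO3 poisoned with Pb(OAc)2, quinoline, EtOAc) would give the bis-(Z)-propenyl ester (2R,15S,16Z)-15-(triethylsilyloxy)octadec-16-en-2-yl (2Z,5S,6Z)-5-(triethylsilyloxy)octa-2,6-dienoate F1. Ring-closing olefin metathesis of F1 (second-generation Grubbs catalyst RuCl2(=CHPh)(H2IMes)(PCy3), CH2Cl2, reflux, high dilution) would then lead under thermodynamic control to the (E)-cycloalkene. The route is rejoined at 19, and step 12 is not needed.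

Step 12. Hydrosilylation may stall at the alkyne between two silyloxy-bearing carbons, or protodesilylation may stay incomplete. The fallback sets out from 17 and lets the hydroxyl groups direct the reduction. Desilylation (HF·pyridine, pyridine, THF) would give the yne-diol (2Z,5S,8S,21R)-5,8-dihydroxydocos-2-en-6-yn-21-olide F2. Hydroxyl-directed trans-hydrostannation ([(η5-C5Me5)RuCl]4, Bu3SnH, CH2Cl2) would give the alkenylstannane (2Z,5S,6Z,8S,21R)-5,8-dihydroxy-6-(tributylstannyl)docosa-2,6-dien-21-olide F3. Protodestannation (copper thiophene-2-carboxylate CuO2CC4H3S, DMF, then aq. NH4Cl) would give the diol. The route is rejoined at 20, and step 13 is not needed.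

Step 14. Acyl migration to the free C5 hydroxyl, oxidation of the allylic carbinols or erosion of facial selectivity may occur on the unprotected diol. The fallback sets out from 19 and puts the epoxidation before the deprotection, under reagent control alone. The same ketone (30 mol%) with Oxone at pH 10.5 (K2CO3, MeCN/dimethoxymethane/H2O, 0 °C), now safe because no free hydroxyl can attack the lactone, would give (2Z,5S,6S,7S,8S,21R)-6,7-epoxy-5,8-bis(triethylsilyloxy)docos-2-en-21-olide F4. HF·pyridine/pyridine would then release the target, rejoining at 21.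

**Further compounds**
F1 | step 11 | (2R,15S,16Z)-15-(triethylsilyloxy)octadec-16-en-2-yl (2Z,5S,6Z)-5-(triethylsilyloxy)octa-2,6-dienoate | C[C@@H](OC(=O)/C=C\C[C@H](O[Si](CC)(CC)CC)/C=C\C)CCCCCCCCCCCC[C@H](O[Si](CC)(CC)CC)/C=C\C
F2 | step 12 | (2Z,5S,8S,21R)-5,8-dihydroxydocos-2-en-6-yn-21-olide | C[C@@H]1CCCCCCCCCCCC[C@H](O)C#C[C@@H](O)C/C=C\C(=O)O1
F3 | step 12 | (2Z,5S,6Z,8S,21R)-5,8-dihydroxy-6-(tributylstannyl)docosa-2,6-dien-21-olide | C[C@@H]1CCCCCCCCCCCC[C@H](O)/C=C(\[Sn](CCCC)(CCCC)CCCC)[C@@H](O)C/C=C\C(=O)O1
F4 | step 14 | (2Z,5S,6S,7S,8S,21R)-6,7-epoxy-5,8-bis(triethylsilyloxy)docos-2-en-21-olide | C[C@@H]1CCCCCCCCCCCC[C@H](O[Si](CC)(CC)CC)[C@H]2O[C@@H]2[C@@H](O[Si](CC)(CC)CC)C/C=C\C(=O)O1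
A1 | direct plan | (2S,3S)-oxirane-2,3-dicarbaldehyde | O=C[C@H]1O[C@@H]1C=O
A2 | direct plan | (4S,5R,6R,7S)-5,6-epoxydeca-1,9-diene-4,7-diol | C=CC[C@H](O)[C@H]1O[C@@H]1[C@@H](O)CC=C
A3 | direct plan | (2Z,5S,6S,7S,8S,21R)-6,7-epoxy-21-hydroxy-5,8-bis(triethylsilyloxy)docos-2-enoic acid | C[C@@H](O)CCCCCCCCCCCC[C@H](O[Si](CC)(CC)CC)[C@H]1O[C@@H]1[C@@H](O[Si](CC)(CC)CC)C/C=C\C(=O)O
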